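The disconnection cuts quinone ring B (C1'–C6') into two pieces. One is a squarate-derived four-carbon unit (C2'=O, C3'-prenyl, C4'-O, C5'=O). The other is the two-carbon unit C1'=C6'H, carried as a 1,1-disubstituted vinyl group on C3 of the chroman. The key step is a Moore-type ring expansion. It opens a 4-alkenyl-4-silyloxycyclobutenone to a dienylketene, whose 6π electrocyclisation forms C5'–C6' and builds the fully substituted ring in one operation. Oxidation in the same flask gives the quinone. The step exploits the contiguous oxygenated C2'–C5' array of ring B. The precursor is a four-membered ring bearing tert-butoxy, prenyl, OSiMe3 and the (3R)-chroman-3-ylvinyl group. C3 is set earlier by asymmetric hydrogenation.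

Key step: step 11

Remark: di-tert-butyl squarate is taken as a catalogue compound; the (R)-ligand in step 6 is chosen by analogy with (E)-2-alkyl-2-alkenoic acids, and the antipodal ligand is used should the sense prove opposite (prenyl = 3-methylbut-2-en-1-yl throughout).

Step 1
Reactants: 1 1,3-dimethoxybenzene; 2 prenyl bromide (1-bromo-3-methylbut-2-ene)
Product: 4 1,3-dimethoxy-2-(3-methylbut-2-en-1-yl)benzene, via aryllithium 3 (not isolated)
Conditions: n-BuLi, THF, 0 °C to rt; then 2, −78 °C to rt
Reagents that add atoms: none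
Why: Directed ortho-metalation removes only the C2–H flanked by both methoxy groups, and the aryllithium displaces the primary allylic bromide in an SN2 alkylation.

Step 2
Reactants: 4 1,3-dimethoxy-2-prenylbenzene
Product: 6 3,5-dimethoxy-4-prenylphenol, via arylboronate 5 (not isolated)
Conditions: [Ir(OMe)(cod)]2 (cat.), dtbpy (cat.), B2pin2, THF, 80 °C; then aq H2O2, NaOH, 0 °C
Reagents that add atoms: hydrogen peroxide OO
Why: Sterically governed iridium-catalysed aromatic C–H borylation reaches only C5–H, the one ring C–H without an ortho substituent, and basic peroxide oxidation of the C–B bond gives the phenol without touching the electron-rich trisubstituted alkene (borylation–oxidation sequence).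

Step 3
Reactants: 6 3,5-dimethoxy-4-prenylphenol
Product: 7 6-hydroxy-2,4-dimethoxy-3-prenylbenzaldehyde
Conditions: MgCl2, Et3N, (CH2O)n, MeCN, reflux; then dilute HCl
Reagents that add atoms: paraformaldehyde (as formaldehyde) C=O
Why: Casnati–Skattebøl magnesium-mediated formylation is ortho-specific; the two ortho positions are equivalent, the para position is blocked, and a second formaldehyde takes up the hydride.

Step 4
Reactants: 7 6-hydroxy-2,4-dimethoxy-3-prenylbenzaldehyde
Product: 8 5,7-dimethoxy-6-prenyl-2H-chromene-3-carbonitrile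
Conditions: acrylonitrile (excess), DABCO, 80 °C
Reagents that add atoms: acrylonitrile C=CC#N
Why: The DABCO-promoted oxa-Michael/intramolecular aldol condensation of a salicylaldehyde with acrylonitrile (Baylis–Hillman-type chromene annulation) builds the pyran ring with a one-carbon handle at C3.

Step 5
Reactants: 8 5,7-dimethoxy-6-prenyl-2H-chromene-3-carbonitrile
Product: 9 5,7-dimethoxy-6-prenyl-2H-chromene-3-carboxylic acid
Conditions: 10% aq NaOH, EtOH, reflux; then 2 M HCl, 0 °C
Reagents that add atoms: sodium hydroxide [Na+].[OH-]; water O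
Why: Alkaline nitrile hydrolysis leaves the aryl ethers, the prenyl group and the chromene double bond untouched.

Step 6
Reactants: 9 5,7-dimethoxy-6-prenyl-2H-chromene-3-carboxylic acid
Product: 10 (3S)-5,7-dimethoxy-6-prenylchromane-3-carboxylic acid
Conditions: Ru(OAc)2[(R)-H8-BINAP] (cat.), H2 (4 atm), MeOH, 25 °C
Reagents that add atoms: none
Why: In this Noyori-type carboxylate-directed asymmetric hydrogenation the acid binds to ruthenium as its carboxylate and the (R)-ligand shields one face of C3=C4, so hydrogen adds to give the (3S) centre, while the non-coordinating trisubstituted prenyl alkene is not reduced, as in the selective hydrogenation of geraniol-type dienes.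

Step 7
Reactants: 10 (3S)-5,7-dimethoxy-6-prenylchromane-3-carboxylic acid
Product: 12 1-[(3S)-5,7-dimethoxy-6-prenylchroman-3-yl]ethan-1-one, via dilithium diolate 11 (not isolated)
Conditions: MeLi (2.2 equiv), Et2O/THF, 0 °C; inverse quench into cold 1 M HCl
Reagents that add atoms: methyllithium [Li]C
Why: In the ketone synthesis from a carboxylic acid and an organolithium, the lithium carboxylate accepts one methyllithium and the diolate collapses only on quench, so over-addition and enolisation at C3 are avoided and the configuration is kept.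

Step 8
Reactants: 12 1-[(3S)-5,7-dimethoxy-6-prenylchroman-3-yl]ethan-1-one
Product: 13 (E)-2,4,6-triisopropylbenzenesulfonylhydrazone of ketone 12 with (3R) descriptor (same spatial arrangement)
Conditions: 2,4,6-triisopropylbenzenesulfonohydrazide, THF, 23 °C
Reagents that add atoms: 2,4,6-triisopropylbenzenesulfonohydrazide CC(C)c1cc(C(C)C)c(S(=O)(=O)NN)c(C(C)C)c1
Why: Hydrazone condensation under near-neutral conditions avoids enolisation at C3 and gives the E isomer, whose N–H lies syn to the methyl group as the next step requires.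

Step 9
Reactants: 13 trisylhydrazone; 14 di-tert-butyl squarate (3,4-di-tert-butoxycyclobut-3-ene-1,2-dione)
Product: 17 2,3-di-tert-butoxy-4-(trimethylsilyloxy)-4-{1-[(3R)-5,7-dimethoxy-6-prenylchroman-3-yl]ethenyl}cyclobut-2-en-1-one (both C4 epimers), via vinyllithium 15 (not isolated), via lithium alkoxide 16 (not isolated)
Conditions: n-BuLi (2.1 equiv), THF, −78 to 0 °C; −78 °C, 14; TMSCl, −78 to 0 °C
Reagents that add atoms: chlorotrimethylsilane C[Si](C)(C)Cl
Why: In the Shapiro reaction, double deprotonation (N–H, then the syn methyl group, not C3–H) and loss of sulfinate and N2 give the 1,1-disubstituted vinyllithium with C3 intact, this adds 1,2 to one of the two equivalent squarate carbonyls, silylation blocks the alkoxide, and the new carbinol centre forms as an epimer mixture that step 11 erases.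

Step 10
Reactants: 17 2,3-di-tert-butoxy-4-silyloxy-4-alkenylcyclobutenone
Product: 20 2-tert-butoxy-3-prenyl-4-(trimethylsilyloxy)-4-{1-[(3R)-5,7-dimethoxy-6-prenylchroman-3-yl]ethenyl}cyclobut-2-en-1-one (both C4 epimers), via barium alkoxide 18 (not isolated), via allylic trifluoroacetate 19 (not isolated)
Conditions: prenyl chloride, Rieke Ba, THF, −78 °C; add 17, −78 °C; (CF3CO)2O, −78 to 0 °C; aq NaHCO3
Reagents that add atoms: prenyl chloride (used as prenylbarium chloride) CC(C)=CCCl
Why: α-Selective allylbarium carbonyl addition (attack through the unsubstituted CH2 terminus, reinforced by crowding at the carbonyl) is followed by the known sequential-addition/1,3-carbonyl-transposition protocol for squarates, in which trifluoroacetylation makes the new alkoxide a leaving group and the distal tert-butoxy group expels it and loses isobutene, so the prenyl carbon ends up next to the silyloxy carbon and the carbonyl next to the remaining tert-butoxy carbon.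

Step 11
Reactants: 20 2-tert-butoxy-3-prenyl-4-silyloxy-4-alkenylcyclobutenone
Product: 24 2-tert-butoxy-3-prenyl-5-[(3R)-5,7-dimethoxy-6-prenylchroman-3-yl]-1,4-benzoquinone, via dienylketene 21 (not isolated), via cyclohexadienone 22 (not isolated), via silyloxyphenol 23 (not isolated)
Conditions: degassed p-xylene, 135 °C; concentrate; PhI(OAc)2, MeCN/H2O, 0 °C
Reagents that add atoms: none
Why: Heating opens the C1–C4 bond of the cyclobutenone by conrotatory 4π electrocyclic ring opening, and the donor OSiMe3 group rotates outward, which forces the alkenyl group inward and gives dienylketene 21 with ketene and vinyl termini cis. Disrotatory 6π electrocyclisation then joins the ketene carbon (future C5') to the vinyl CH2 (future C6'), closing the six-membered carbocycle as dienone 22, which tautomerises to the silyl-protected hydroquinone 23. The closest known reaction type is the Moore rearrangement of 4-alkenyl-4-oxycyclobutenones to hydroquinones and quinones. No stereocentre is created: both C4 epimers of 20 converge because that carbon becomes sp2, and C3 of the chroman lies outside the pericyclic array and keeps its configuration under the neutral conditions. No regiochemical choice arises, since prenyl (next to the carbinol carbon) and tert-butoxy (next to the carbonyl) are already fixed on the four-membered ring, and the conjugated, cis-disposed vinyl group outcompetes the remote prenyl alkenes for the ketene. PhI(OAc)2 in aqueous acetonitrile oxidises the electron-rich p-silyloxyphenol, with loss of the silyl group, much faster than it attacks ring A or the alkenes.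

Step 12
Reactants: 24 tert-butoxyquinone
Product: 25 2-hydroxy-3-prenyl-5-[(3R)-5,7-dimethoxy-6-prenylchroman-3-yl]-1,4-benzoquinone (target)
Conditions: CF3CO2H, CH2Cl2, 0 °C, short contact; aq NaHCO3
Reagents that add atoms: none
Why: Acidolysis of the vinylogous tert-butyl ester (E1 loss of isobutene) should be far faster than protonation of the trisubstituted alkenes or cleavage of the aryl methyl ethers, and it does not involve C3.

Compound list
1 | 1,3-dimethoxybenzene | COc1cccc(OC)c1 | starting material
2 | prenyl bromide (1-bromo-3-methylbut-2-ene) | CC(C)=CCBr | starting material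
3 | 2,6-dimethoxyphenyllithium | [Li]c1c(OC)cccc1OC | intermediate
4 | 1,3-dimethoxy-2-(3-methylbut-2-en-1-yl)benzene | COc1cccc(OC)c1CC=C(C)C | intermediate
5 | 2-(3,5-dimethoxy-4-prenylphenyl)-4,4,5,5-tetramethyl-1,3,2-dioxaborolane | COc1cc(B2OC(C)(C)C(C)(C)O2)cc(OC)c1CC=C(C)C | intermediate
6 | 3,5-dimethoxy-4-prenylphenol | COc1cc(O)cc(OC)c1CC=C(C)C | intermediate
7 | 6-hydroxy-2,4-dimethoxy-3-prenylbenzaldehyde | COc1cc(O)c(C=O)c(OC)c1CC=C(C)C | intermediate
8 | 5,7-dimethoxy-6-prenyl-2H-chromene-3-carbonitrile | COc1cc2c(c(OC)c1CC=C(C)C)C=C(C#N)CO2 | intermediate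
9 | 5,7-dimethoxy-6-prenyl-2H-chromene-3-carboxylic acid | COc1cc2c(c(OC)c1CC=C(C)C)C=C(C(=O)O)CO2 | intermediate
10 | (3S)-5,7-dimethoxy-6-prenylchromane-3-carboxylic acid | COc1cc2c(c(OC)c1CC=C(C)C)C[C@H](C(=O)O)CO2 | intermediate
11 | dilithium 1-[(3S)-5,7-dimethoxy-6-prenylchroman-3-yl]ethane-1,1-diolate | COc1cc2c(c(OC)c1CC=C(C)C)C[C@H](C(C)([O-])[O-])CO2.[Li+].[Li+] | intermediate
12 | 1-[(3S)-5,7-dimethoxy-6-prenylchroman-3-yl]ethan-1-one | COc1cc2c(c(OC)c1CC=C(C)C)C[C@H](C(C)=O)CO2 | intermediate
13 | (E)-N'-{1-[(3R)-5,7-dimethoxy-6-prenylchroman-3-yl]ethylidene}-2,4,6-triisopropylbenzenesulfonohydrazide | COc1cc2c(c(OC)c1CC=C(C)C)C[C@H](/C(C)=N/NS(=O)(=O)c1c(C(C)C)cc(C(C)C)cc1C(C)C)CO2 | intermediate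
14 | di-tert-butyl squarate (3,4-di-tert-butoxycyclobut-3-ene-1,2-dione) | CC(C)(C)OC1=C(OC(C)(C)C)C(=O)C1=O | starting material
15 | 1-[(3R)-5,7-dimethoxy-6-prenylchroman-3-yl]ethenyllithium | COc1cc2c(c(OC)c1CC=C(C)C)C[C@H](C([Li])=C)CO2 | intermediate
16 | lithium 2,3-di-tert-butoxy-4-oxo-1-{1-[(3R)-5,7-dimethoxy-6-prenylchroman-3-yl]ethenyl}cyclobut-2-en-1-olate (both carbinol epimers) | COc1cc2c(c(OC)c1CC=C(C)C)C[C@H](C(=C)C1([O-])C(=O)C(OC(C)(C)C)=C1OC(C)(C)C)CO2.[Li+] | intermediate
17 | 2,3-di-tert-butoxy-4-(trimethylsilyloxy)-4-{1-[(3R)-5,7-dimethoxy-6-prenylchroman-3-yl]ethenyl}cyclobut-2-en-1-one (both C4 epimers) | COc1cc2c(c(OC)c1CC=C(C)C)C[C@H](C(=C)C1(O[Si](C)(C)C)C(=O)C(OC(C)(C)C)=C1OC(C)(C)C)CO2 | intermediate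
18 | chlorobarium 2,3-di-tert-butoxy-1-prenyl-4-(trimethylsilyloxy)-4-{1-[(3R)-5,7-dimethoxy-6-prenylchroman-3-yl]ethenyl}cyclobut-2-en-1-olate (diastereomer mixture) | COc1cc2c(c(OC)c1CC=C(C)C)C[C@H](C(=C)C1(O[Si](C)(C)C)C([O-])(CC=C(C)C)C(OC(C)(C)C)=C1OC(C)(C)C)CO2.[Ba+2].[Cl-] | intermediate
19 | trifluoroacetate ester of the tertiary alcohol corresponding to 18 (diastereomer mixture) | COc1cc2c(c(OC)c1CC=C(C)C)C[C@H](C(=C)C1(O[Si](C)(C)C)C(OC(=O)C(F)(F)F)(CC=C(C)C)C(OC(C)(C)C)=C1OC(C)(C)C)CO2 | intermediate
20 | 2-tert-butoxy-3-prenyl-4-(trimethylsilyloxy)-4-{1-[(3R)-5,7-dimethoxy-6-prenylchroman-3-yl]ethenyl}cyclobut-2-en-1-one (both C4 epimers) | COc1cc2c(c(OC)c1CC=C(C)C)C[C@H](C(=C)C1(O[Si](C)(C)C)C(CC=C(C)C)=C(OC(C)(C)C)C1=O)CO2 | intermediate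
21 | 2-tert-butoxy-3-prenyl-4-(trimethylsilyloxy)-5-[(3R)-5,7-dimethoxy-6-prenylchroman-3-yl]hexa-1,3,5-trien-1-one (dienylketene; ketene and vinyl groups cis on C3=C4) | COc1cc2c(c(OC)c1CC=C(C)C)C[C@H](C(=C)/C(O[Si](C)(C)C)=C(CC=C(C)C)\C(OC(C)(C)C)=C=O)CO2 | intermediate
22 | 2-tert-butoxy-3-prenyl-4-(trimethylsilyloxy)-5-[(3R)-5,7-dimethoxy-6-prenylchroman-3-yl]cyclohexa-2,4-dien-1-one | COc1cc2c(c(OC)c1CC=C(C)C)C[C@H](C1=C(O[Si](C)(C)C)C(CC=C(C)C)=C(OC(C)(C)C)C(=O)C1)CO2 | intermediate
23 | 2-tert-butoxy-3-prenyl-4-(trimethylsilyloxy)-5-[(3R)-5,7-dimethoxy-6-prenylchroman-3-yl]phenol | COc1cc2c(c(OC)c1CC=C(C)C)C[C@H](c1cc(O)c(OC(C)(C)C)c(CC=C(C)C)c1O[Si](C)(C)C)CO2 | intermediate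
24 | 2-tert-butoxy-3-prenyl-5-[(3R)-5,7-dimethoxy-6-prenylchroman-3-yl]-1,4-benzoquinone | COc1cc2c(c(OC)c1CC=C(C)C)C[C@H](C1=CC(=O)C(OC(C)(C)C)=C(CC=C(C)C)C1=O)CO2 | intermediate
25 | 2-hydroxy-3-prenyl-5-[(3R)-5,7-dimethoxy-6-prenylchroman-3-yl]-1,4-benzoquinone | COc1cc2c(c(OC)c1CC=C(C)C)C[C@H](C1=CC(=O)C(O)=C(CC=C(C)C)C1=O)CO2 | target

Total step count: 12. Longest linear sequence: 12 steps (1 to 25); 2 and 14 enter as purchased compounds.

Steps most likely to fail

Step 10. The prenyl metal may react through its substituted γ-terminus (allylic transposition of the transferred group). The crowded vinylogous ester carbonyl may also resist addition. The fallback sets out from 17. Allylmagnesium bromide, which has no regiochemical ambiguity, is added in THF at −78 °C, and the same trifluoroacetic anhydride-triggered carbonyl transposition should give 3-allyl-2-tert-butoxy-4-(trimethylsilyloxy)-4-{1-[(3R)-5,7-dimethoxy-6-prenylchroman-3-yl]ethenyl}cyclobut-2-en-1-one F1. Olefin cross-metathesis with 2-methyl-2-butene (second-generation Grubbs catalyst, CH2Cl2, 40 °C) runs well below the ring-opening temperature and leaves the hindered 1,1-disubstituted alkene inert. It converts allyl into prenyl and comes back to the route at 20.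

Step 12. Under acid, the freed hydroxyl oxygen may cyclise onto the protonated neighbouring prenyl double bond, closing a dimethylpyran ring. The fallback removes the tert-butyl group before that prenyl group exists. It sets out from 17 and passes through the allyl cyclobutenone F1 described above. Ring expansion and oxidation as in step 11 should give 3-allyl-2-tert-butoxy-5-[(3R)-5,7-dimethoxy-6-prenylchroman-3-yl]-1,4-benzoquinone F2. Trifluoroacetic acid then frees 3-allyl-2-hydroxy-5-[(3R)-5,7-dimethoxy-6-prenylchroman-3-yl]-1,4-benzoquinone F3, whose monosubstituted alkene is much harder to protonate. A final cross-metathesis with 2-methyl-2-butene (quinones are tolerated by ruthenium carbenes) comes back to the route at 25.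

Step 6. Enantiofacial discrimination on this peri-substituted chromene acid may be insufficient. The fallback replaces catalytic induction by classical resolution and sets out from 9. Carboxylate-directed hydrogenation with an achiral cationic rhodium catalyst ([Rh(nbd)(dppb)]BF4, Et3N, H2, MeOH) should give racemic 5,7-dimethoxy-6-prenylchromane-3-carboxylic acid F4. Crystallisation with 1-phenylethylamine (the enantiomer that forms the less soluble pair with the wanted acid) gives the 1-phenylethylammonium (3S)-5,7-dimethoxy-6-prenylchromane-3-carboxylate salt F5. Acidification comes back to the route at 10.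

Further compounds
F1 | step 10 | 3-allyl-2-tert-butoxy-4-(trimethylsilyloxy)-4-{1-[(3R)-5,7-dimethoxy-6-prenylchroman-3-yl]ethenyl}cyclobut-2-en-1-one (both C4 epimers) | COc1cc2c(c(OC)c1CC=C(C)C)C[C@H](C(=C)C1(O[Si](C)(C)C)C(CC=C)=C(OC(C)(C)C)C1=O)CO2
F2 | step 12 | 3-allyl-2-tert-butoxy-5-[(3R)-5,7-dimethoxy-6-prenylchroman-3-yl]-1,4-benzoquinone | COc1cc2c(c(OC)c1CC=C(C)C)C[C@H](C1=CC(=O)C(OC(C)(C)C)=C(CC=C)C1=O)CO2
F3 | step 12 | 3-allyl-2-hydroxy-5-[(3R)-5,7-dimethoxy-6-prenylchroman-3-yl]-1,4-benzoquinone | COc1cc2c(c(OC)c1CC=C(C)C)C[C@H](C1=CC(=O)C(O)=C(CC=C)C1=O)CO2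
F4 | step 6 | racemic 5,7-dimethoxy-6-prenylchromane-3-carboxylic acid | COc1cc2c(c(OC)c1CC=C(C)C)CC(C(=O)O)CO2
F5 | step 6 | 1-phenylethylammonium (3S)-5,7-dimethoxy-6-prenylchromane-3-carboxylate (hand of the amine not drawn) | COc1cc2c(c(OC)c1CC=C(C)C)C[C@H](C(=O)[O-])CO2.CC([NH3+])c1ccccc1
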